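**Assumption:** the target has no stereocentre or other stereogenic element (it is achiral), so no stereocontrol is needed; atraric acid (a bulk fragrance chemical) and everninic acid are taken as catalogue materials.

## Retrosynthetic overview

1. Hypothamnolic acid ⇐ its ring B benzyl ester (hydrogenolysis) ⇐ the ring A C3-formyl depside (chlorite oxidation) ⇐ the C3-unsubstituted depside (ortho-formylation; ring B has no free ring position, so only ring A can react).
2. Depside ⇐ aryl C5–O bond, made by dehydrogenative C–H aroyloxylation of benzyl β-orcinolcarboxylate with free everninic acid on trivalent iodine (key step, new).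
3. Benzyl β-orcinolcarboxylate ⇐ atraric acid (saponification, then carboxylate benzylation).
4. Ring order: neither ring is built; both benzene rings are bought. Ring B is prepared first, ring A is attached second and completed last.

## Route

Step 1
Reactants: 1 methyl 2,4-dihydroxy-3,6-dimethylbenzoate (atraric acid)
Product: 2 2,4-dihydroxy-3,6-dimethylbenzoic acid
Conditions: KOH (8 equiv), H2O/DMSO 1:1, N2, 70 °C; then 2 M HCl, 0 °C
Reagents that add atoms: potassium hydroxide, [K+].[OH-]
Why: Saponification of the hindered salicylate ester is driven by excess hydroxide in DMSO/water, and cold acidification precipitates the acid before this β-resorcylic acid can decarboxylate.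

Step 2
Reactants: 2 2,4-dihydroxy-3,6-dimethylbenzoic acid
Product: 3 benzyl 2,4-dihydroxy-3,6-dimethylbenzoate
Conditions: BnBr (1.05 equiv), KHCO3 (1.2 equiv), DMF, 40 °C
Reagents that add atoms: benzyl bromide, BrCc1ccccc1
Why: SN2 O-alkylation of the carboxylate; hydrogencarbonate deprotonates only the carboxyl group, so the two phenols stay free.

Step 3
Reactants: 3 benzyl 2,4-dihydroxy-3,6-dimethylbenzoate; 4 2-hydroxy-4-methoxy-6-methylbenzoic acid (everninic acid)
Product: 8 benzyl 2,4-dihydroxy-5-[(2-hydroxy-4-methoxy-6-methylbenzoyl)oxy]-3,6-dimethylbenzoate, via bis(aroyloxy)phenyliodane 5 (not isolated), via aryloxy(aroyloxy)phenyliodane 6 (not isolated), via ortho-quinol ester 7 (not isolated)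
Conditions: PhI(OAc)2 (1.0 equiv), 4 (2.1 equiv), PhCl, 50 °C, 20 mbar (AcOH distilled off); then 3 (1.2 equiv, slow addition), CH2Cl2/(CF3)2CHOH 4:1, −30 °C to 0 °C
Reagents that add atoms: (diacetoxyiodo)benzene, CC(=O)OI(OC(C)=O)c1ccccc1 (its PhI unit is carried only in the non-isolated 5 and 6 and leaves as iodobenzene; no reagent atom remains in 8)
Why: Proposed new method: ligand exchange of both acetates for the carboxylate of 4 gives the trivalent-iodine bis(aroyloxy)iodane 5, the free, non-chelated 4-hydroxyl of 3 then displaces one aroyloxy ligand to give aryloxy-λ3-iodane 6, and reductive collapse to monovalent iodine (PhI) delivers the remaining iodine-bound aroyloxy group to C5, the only hydrogen-bearing and least hindered ortho/para carbon of ring B (ortho delivery from O4 and para delivery from O2 converge there), giving dienone 7, which tautomerises irreversibly to the aromatic 5-O-aroyl product with the 4-hydroxyl free; the chelated hydroxyl of ring A should stay out of the redox event because it is far less acidic and a six-membered salicylate chelate cannot span the trans positions of the hypervalent O–I–O bond; the closest known reaction types are the Wessely-type and PhI(OAc)2 ortho-acetoxylation of phenols, trivalent-iodine oxidative spirolactonisation of phenolic acids and the ortho-benzoyloxylation of phenols by dibenzoyl peroxide, none of which has been used for intermolecular transfer of a hindered ortho-hydroxyaroyloxy ligand to a phenol C–H bond to make a depside.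

Step 4
Reactants: 8 benzyl 2,4-dihydroxy-5-[(2-hydroxy-4-methoxy-6-methylbenzoyl)oxy]-3,6-dimethylbenzoate
Product: 10 benzyl 5-[(3-formyl-2-hydroxy-4-methoxy-6-methylbenzoyl)oxy]-2,4-dihydroxy-3,6-dimethylbenzoate, via aryl chloro(methoxy)methane 9 (not isolated)
Conditions: TiCl4 (4 equiv), Cl2CHOMe (1.5 equiv), CH2Cl2, −20 °C to 0 °C; then 1 M HCl, 0 °C
Reagents that add atoms: dichloromethyl methyl ether, COC(Cl)Cl; water, O
Why: Rieche formylation (Friedel–Crafts alkylation by the TiCl4-activated chloro ether, then hydrolysis): ring B has no ring hydrogen, and in ring A the titanium phenoxide directs the electrophile to C3, the only position ortho to the hydroxyl, rather than to C5 between OMe and Me; the cold, short exposure spares the aryl ester and the methyl ether, and any loss of the benzyl ester would be harmless because it is removed in step 6.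

Step 5
Reactants: 10 benzyl 5-[(3-formyl-2-hydroxy-4-methoxy-6-methylbenzoyl)oxy]-2,4-dihydroxy-3,6-dimethylbenzoate
Product: 11 3-({3-[(benzyloxy)carbonyl]-4,6-dihydroxy-2,5-dimethylphenoxy}carbonyl)-2-hydroxy-6-methoxy-4-methylbenzoic acid
Conditions: NaClO2 (3 equiv), NaH2PO4 (4 equiv), 2-methyl-2-butene (30 equiv), t-BuOH/THF/H2O, 0 °C to rt
Reagents that add atoms: sodium chlorite, [Na+].[O-]Cl=O
Why: Pinnick (Lindgren) oxidation: chlorous acid adds to the aldehyde and fragments to the carboxylic acid, the alkene traps the hypochlorous acid so the phenolic rings are not chlorinated, and both esters are inert.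

Step 6
Reactants: 11 3-({3-[(benzyloxy)carbonyl]-4,6-dihydroxy-2,5-dimethylphenoxy}carbonyl)-2-hydroxy-6-methoxy-4-methylbenzoic acid
Product: 12 hypothamnolic acid, 3-[(3-carboxy-4,6-dihydroxy-2,5-dimethylphenoxy)carbonyl]-2-hydroxy-6-methoxy-4-methylbenzoic acid
Conditions: H2 (1 atm), 10% Pd/C, EtOAc, rt
Reagents that add atoms: none
Why: Hydrogenolysis of the benzylic C–O bond frees the ring B carboxyl under neutral conditions that leave the depside aryl ester, the methyl ether and the phenols intact.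

## Compound list

1 | methyl 2,4-dihydroxy-3,6-dimethylbenzoate (atraric acid) | COC(=O)c1c(C)cc(O)c(C)c1O | starting material
2 | 2,4-dihydroxy-3,6-dimethylbenzoic acid | OC(=O)c1c(C)cc(O)c(C)c1O | intermediate
3 | benzyl 2,4-dihydroxy-3,6-dimethylbenzoate | O=C(OCc1ccccc1)c1c(C)cc(O)c(C)c1O | intermediate
4 | 2-hydroxy-4-methoxy-6-methylbenzoic acid (everninic acid) | COc1cc(C)c(C(=O)O)c(O)c1 | starting material
5 | bis(2-hydroxy-4-methoxy-6-methylbenzoyloxy)(phenyl)-λ3-iodane | COc1cc(C)c(C(=O)OI(OC(=O)c2c(C)cc(OC)cc2O)c2ccccc2)c(O)c1 | intermediate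
6 | {4-[(benzyloxy)carbonyl]-3-hydroxy-2,5-dimethylphenoxy}(2-hydroxy-4-methoxy-6-methylbenzoyloxy)(phenyl)-λ3-iodane | O=C(OCc1ccccc1)c1c(C)cc(OI(OC(=O)c2c(C)cc(OC)cc2O)c2ccccc2)c(C)c1O | intermediate
7 | benzyl 2-hydroxy-5-[(2-hydroxy-4-methoxy-6-methylbenzoyl)oxy]-3,6-dimethyl-4-oxocyclohexa-2,6-diene-1-carboxylate (transient sp3 centre at C5, racemic, lost on tautomerisation) | O=C(OCc1ccccc1)C1=C(C)C(OC(=O)c2c(C)cc(OC)cc2O)C(=O)C(C)=C1O | intermediate
8 | benzyl 2,4-dihydroxy-5-[(2-hydroxy-4-methoxy-6-methylbenzoyl)oxy]-3,6-dimethylbenzoate | COc1cc(C)c(C(=O)Oc2c(C)c(C(=O)OCc3ccccc3)c(O)c(C)c2O)c(O)c1 | intermediate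
9 | benzyl 5-({3-[chloro(methoxy)methyl]-2-hydroxy-4-methoxy-6-methylbenzoyl}oxy)-2,4-dihydroxy-3,6-dimethylbenzoate (transient, racemic at the chloro ether carbon) | COc1cc(C)c(C(=O)Oc2c(C)c(C(=O)OCc3ccccc3)c(O)c(C)c2O)c(O)c1C(Cl)OC | intermediate
10 | benzyl 5-[(3-formyl-2-hydroxy-4-methoxy-6-methylbenzoyl)oxy]-2,4-dihydroxy-3,6-dimethylbenzoate | COc1cc(C)c(C(=O)Oc2c(C)c(C(=O)OCc3ccccc3)c(O)c(C)c2O)c(O)c1C=O | intermediate
11 | 3-({3-[(benzyloxy)carbonyl]-4,6-dihydroxy-2,5-dimethylphenoxy}carbonyl)-2-hydroxy-6-methoxy-4-methylbenzoic acid | COc1cc(C)c(C(=O)Oc2c(C)c(C(=O)OCc3ccccc3)c(O)c(C)c2O)c(O)c1C(=O)O | intermediate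
12 | hypothamnolic acid | COc1cc(C)c(C(=O)Oc2c(C)c(C(=O)O)c(O)c(C)c2O)c(O)c1C(=O)O | target

## Step count and risk

Total steps: 6. Longest linear sequence: 6 (1 → 2 → 3 → 8 → 10 → 11 → 12); 4 enters at step 3.

**Step 3 (new oxidative aroyloxylation).** Risks are over-oxidation of 8, oxidative C–C dimerisation of 3, attack at the methyl-bearing C3, and oxidation of the phenolic ring of 4 on iodine. The fallback uses known chemistry only and sets out from 3. Teuber oxidation with (KSO3)2NO (KH2PO4 buffer, acetone/H2O, 0 °C) at the free position para to the 2-hydroxyl gives benzyl 4-hydroxy-2,5-dimethyl-3,6-dioxocyclohexa-1,4-diene-1-carboxylate F1. Reduction with aqueous Na2S2O4 gives benzyl 2,4,5-trihydroxy-3,6-dimethylbenzoate F2. F2 is esterified with 4 by the classical mixed-anhydride depside method ((CF3CO)2O, toluene, rt). The 5-hydroxyl is the most nucleophilic one, since the 2-hydroxyl is chelated and the 4-hydroxyl is para-conjugated to the ester, and any 4-O-acyl isomer can be equilibrated to the 5-O ester. This returns to the route at 8.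

**Step 4 (formylation on the depside).** Risks are a C3/C5 mixture and Lewis-acid damage to the ester or the methyl ether. The fallback installs the formyl group before the depside bond and sets out from 4. BnBr/KHCO3/DMF gives benzyl 2-hydroxy-4-methoxy-6-methylbenzoate F3. Magnesium-phenoxide-directed ortho-formylation (MgCl2, Et3N, paraformaldehyde, MeCN, reflux; only one ortho position is free) gives benzyl 3-formyl-2-hydroxy-4-methoxy-6-methylbenzoate F4. Brief hydrogenolysis (H2, Pd/C, EtOAc; the chelated aldehyde survives) gives 3-formyl-2-hydroxy-4-methoxy-6-methylbenzoic acid F5. F5 then replaces 4 in the step 3 protocol with 3, passing through bis(3-formyl-2-hydroxy-4-methoxy-6-methylbenzoyloxy)(phenyl)-λ3-iodane F6, {4-[(benzyloxy)carbonyl]-3-hydroxy-2,5-dimethylphenoxy}(3-formyl-2-hydroxy-4-methoxy-6-methylbenzoyloxy)(phenyl)-λ3-iodane F7 and benzyl 5-[(3-formyl-2-hydroxy-4-methoxy-6-methylbenzoyl)oxy]-2-hydroxy-3,6-dimethyl-4-oxocyclohexa-2,6-diene-1-carboxylate F8. If step 3 has itself been replaced, F5 is instead esterified with the triol F2 using (CF3CO)2O. Either way the route is rejoined at 10.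

**Step 5 (chlorite oxidation beside three free phenols).** Risks are quinone formation on the electron-rich ring B and chlorination at C5 of ring A. The fallback masks the phenols with groups that the final hydrogenolysis removes anyway, and sets out from 10. Benzyl chloroformate with pyridine and catalytic DMAP in CH2Cl2 gives benzyl 2,4-bis{[(benzyloxy)carbonyl]oxy}-5-[(2-{[(benzyloxy)carbonyl]oxy}-3-formyl-4-methoxy-6-methylbenzoyl)oxy]-3,6-dimethylbenzoate F9. The same NaClO2 oxidation on this non-phenolic substrate gives 2-{[(benzyloxy)carbonyl]oxy}-3-[(3-[(benzyloxy)carbonyl]-4,6-bis{[(benzyloxy)carbonyl]oxy}-2,5-dimethylphenoxy)carbonyl]-6-methoxy-4-methylbenzoic acid F10. One hydrogenolysis (H2, Pd/C, EtOAc) removes the benzyl ester and the three benzyl carbonates and returns to the route at 12.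

## Further compounds

F1 | step 3 | benzyl 4-hydroxy-2,5-dimethyl-3,6-dioxocyclohexa-1,4-diene-1-carboxylate | O=C(OCc1ccccc1)C1=C(C)C(=O)C(O)=C(C)C1=O
F2 | step 3 | benzyl 2,4,5-trihydroxy-3,6-dimethylbenzoate | O=C(OCc1ccccc1)c1c(C)c(O)c(O)c(C)c1O
F3 | step 4 | benzyl 2-hydroxy-4-methoxy-6-methylbenzoate | COc1cc(C)c(C(=O)OCc2ccccc2)c(O)c1
F4 | step 4 | benzyl 3-formyl-2-hydroxy-4-methoxy-6-methylbenzoate | COc1cc(C)c(C(=O)OCc2ccccc2)c(O)c1C=O
F5 | step 4 | 3-formyl-2-hydroxy-4-methoxy-6-methylbenzoic acid | COc1cc(C)c(C(=O)O)c(O)c1C=O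
F6 | step 4 | bis(3-formyl-2-hydroxy-4-methoxy-6-methylbenzoyloxy)(phenyl)-λ3-iodane | COc1cc(C)c(C(=O)OI(OC(=O)c2c(C)cc(OC)c(C=O)c2O)c2ccccc2)c(O)c1C=O
F7 | step 4 | {4-[(benzyloxy)carbonyl]-3-hydroxy-2,5-dimethylphenoxy}(3-formyl-2-hydroxy-4-methoxy-6-methylbenzoyloxy)(phenyl)-λ3-iodane | O=C(OCc1ccccc1)c1c(C)cc(OI(OC(=O)c2c(C)cc(OC)c(C=O)c2O)c2ccccc2)c(C)c1O
F8 | step 4 | benzyl 5-[(3-formyl-2-hydroxy-4-methoxy-6-methylbenzoyl)oxy]-2-hydroxy-3,6-dimethyl-4-oxocyclohexa-2,6-diene-1-carboxylate | O=C(OCc1ccccc1)C1=C(C)C(OC(=O)c2c(C)cc(OC)c(C=O)c2O)C(=O)C(C)=C1O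
F9 | step 5 | benzyl 2,4-bis{[(benzyloxy)carbonyl]oxy}-5-[(2-{[(benzyloxy)carbonyl]oxy}-3-formyl-4-methoxy-6-methylbenzoyl)oxy]-3,6-dimethylbenzoate | COc1cc(C)c(C(=O)Oc2c(C)c(C(=O)OCc3ccccc3)c(OC(=O)OCc3ccccc3)c(C)c2OC(=O)OCc2ccccc2)c(OC(=O)OCc2ccccc2)c1C=O
F10 | step 5 | 2-{[(benzyloxy)carbonyl]oxy}-3-[(3-[(benzyloxy)carbonyl]-4,6-bis{[(benzyloxy)carbonyl]oxy}-2,5-dimethylphenoxy)carbonyl]-6-methoxy-4-methylbenzoic acid | COc1cc(C)c(C(=O)Oc2c(C)c(C(=O)OCc3ccccc3)c(OC(=O)OCc3ccccc3)c(C)c2OC(=O)OCc2ccccc2)c(OC(=O)OCc2ccccc2)c1C(=O)O
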